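## Analysis of the target

CNP0267891.2 is a pentamer of guaiacylpropane units: rings A and B are joined through a 2‑aryl‑3‑hydroxymethyl‑4‑benzyl tetrahydrofuran (O–C7, C7–C8, C8–C8', C9'–O), and ring B is extended by three trans‑2‑aryl‑3‑hydroxymethyl‑2,3‑dihydrobenzofurans (unit 1: ring B fused, ring C on C2; unit 2: ring C fused, ring D on C2; unit 3: ring D fused, ring E on C2). There are nine stereocentres in four isolated groups: the tetrahydrofuran is (7R,8S,8'S), with the aryl group trans to the hydroxymethyl group and the hydroxymethyl group cis to the benzyl group, units 1 and 2 are (2S,3R) and unit 3 is (2R,3S). The groups are separated by arene spacers, so none can pass its configuration on, and the sense changes between unit 2 and unit 3; each group therefore needs its own source of absolute control. Sensitive functions are two free guaiacyl phenols, four primary alcohols and four benzylic C–O bonds para to an aryl oxygen (C7 and the three C2 atoms). These bonds ionise under acid, and the tetrahydrofuran can in addition rearrange by Friedel–Crafts attack of ring A on C7. The difficulty is thus repetition with changing sense: the same ring has to be built three times along an acid‑labile chain, trans each time, with an absolute configuration that can be chosen freely at each unit. The strategy rests on one feature: in every dihydrobenzofuran the ring oxygen is ortho to the arene carbon that bears C3, and the arene carbon para to that oxygen bears the benzylic carbon of the next unit. C3 is therefore the exocyclic carbon of an o‑quinone methide, C2 is a benzylic sulfonium ylide carbon, and a para ester on the methide precursor is the relay to the next ylide.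

## Retrosynthetic reasoning

**Deprotection.** Target 50 is traced to 49, in which the two phenols and three of the four primary alcohols are TIPS ethers. TIPS is preferred to smaller silyl groups: an aryl silyl ether para to a benzylic sulfonium carbon must survive carbonate base, and the primary ethers must survive a sulfinic acid and a catalytic acid step.

**Tetrahydrofuran (O–C7, then C7–C8).** 49 is opened at O–C7 to triol 48. C7 is benzylic and para to the ring oxygen of unit 1, so it ionises under mild acid and is captured by the C9' hydroxyl; the aryl group ends trans to the two cis substituents on C8 and C8'. Triol 48 comes from lactone 47 by hydride reduction, and 47 from an aldol bond C7–C8 between aldehyde 35 and enolate 46 of lactone 45. The benzyl group on C8' sends the aldehyde to the opposite enolate face, and this trans lactone becomes the cis hydroxymethyl/benzyl pair of the new ring. All three ring centres thus derive from the single centre of 45, which comes from auxiliary‑directed alkylation (43 from 41, made from acid 38 and oxazolidinone 39; 38 from 36).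

**Unit 1 (O–C2 and C2–C3).** Ester 33 is cut into sulfonium salt 30 and sulfone 6. Both bonds to C2 are cut because C2 can be nucleophile and electrophile in turn as an ylide, while C3 with ring B is the methide released from 6. The forward step must form the trans ring with 2S,3R under control of the sulfide.

**Unit 2.** Ester 27 is cut in the same way into salt 24 and a second copy of 6.

**Unit 3 (key disconnection).** Ester 18 is cut into salt 14 and a third copy of 6. Here the opposite sense (2R,3S) is needed, so the mirror‑image sulfide is used; nothing else changes.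

**Relay.** Each ester becomes the next ylide precursor by reduction, bromination and S‑alkylation: 30 from 29, 28 and 27 with sulfide 23; 24 from 20, 19 and 18 with 23. Sulfide 23 comes from diol 21 through dimesylate 22 with double inversion.

**Sulfone 6.** The sulfinate leaving group is installed by benzylic substitution on alcohol 5, which comes from diol 4 by silylation, 4 from styrene 3 by dihydroxylation, 3 from bromide 2 by vinylation, and 2 from methyl vanillate (1). The building block is racemic, because its stereocentre vanishes in the methide.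

**Salt 14.** It is cut at the S–CH2 bond into bromide 10 (from 9, 8 and vanillin 7) and sulfide 13 (from diol 11 through dimesylate 12).

## Alternatives that were turned down

**Alternative 1:** The C3–C3a bond of unit 1 is made last: the dihydrofuran is traced back to the six‑membered ring of flavanone A2, whose carbonyl carbon leaves the ring and becomes the C3 ester of A1. In the forward step A2 forms its methyl enol ether in acidic trimethyl orthoformate, PhI(OAc)2 adds to C3, and ring B shifts from C4 to C3 as the phenyliodanyl group departs; the cation at C4 is captured as the methyl ester, giving trans diester A1.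
- For it: this ring contraction is an established reaction of flavanones, so on precedent for the key step it is stronger than the chosen route. C2 of A2 is not touched, and the C3 ester allows equilibration to trans.
- Against it: C2 must be set earlier in A2, and that centre can racemise by reversible ring opening under the strongly acidic conditions. The electron‑rich arenes compete as sites of oxidation. A1 carries two esters, of which only the aliphatic one may be reduced. The bromine in A1 shows that every further unit needs a new acyl group, a condensation, an asymmetric ring closure and a contraction.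
- Comparison: the chosen strategy forms two bonds and both centres of a unit in one step from one repeated building block (6), delivers C3 at the alcohol oxidation level, and changes the absolute sense by the sulfide enantiomer alone. It pays with a key step that is not yet demonstrated.

**Alternative 2:** The cuts are C7'–C8' and C8–C7 around a four‑carbon lactone; the dihydrobenzofurans are not touched. In the forward step lithiated dithiane A4 adds to butenolide A5 anti to the menthyloxy group, and the lactone enolate is trapped by aldehyde A6 to give A3.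
- For it: three components are joined in one flask, both lactone centres come from a cheap auxiliary, and the union is highly convergent. For the C8–C8' unit it is at least as strong as the lactone aldol used in the endgame here, and it saves the separate synthesis of 45.
- Against it: A6 already holds all three dihydrobenzofurans and six stereocentres, so the alternative does not say how the repeating units are made. After the union the dithiane has to be removed reductively (Raney Ni) beside four benzylic C–O bonds, and the acetal carbon has to be reduced.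
- Comparison: the chosen strategy spends its key step on the repeating dihydrobenzofuran problem and ends with an aldol that needs no desulfurisation. Its endgame is less convergent by one C–C bond.

**Alternative 3:** The C2–C3 bonds of units 1 and 2 are cut together: each C3 becomes a diazo ester carbon on the arene that will be fused, and each C2 a benzylic CH2 of an aryl benzyl ether, as in bis(diazo ester) A8. In the forward step Rh2(R‑PTTL)4 or its mirror image decomposes both diazo groups, each carbene inserts into the neighbouring ArO–CH2–Ar bond, and DBU epimerises C3 to give trans,trans triester A7.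
- For it: enantioselective C–H insertion of this kind is known, it is catalytic in the chiral element, and it closes two rings in one step from ethers that are easy to assemble. On precedent and on economy of chirality it is stronger than a stoichiometric sulfide.
- Against it: the insertion gives the cis ester first, so C3 depends on a later equilibration. Two carbenes must react cleanly in a molecule with many electron‑rich arenes and further benzylic ether C–H bonds. A7 holds three esters, two to be reduced to alcohols and one to the aldehyde level. Unit 3, of opposite sense, still has to be made by other means before A8.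
- Comparison: the chosen strategy gives the trans ring directly, needs no ester differentiation, and uses the same operation for all three units. The sulfide it consumes is recovered in the same step.

Key step: step 12

Assumption (remark on the chemistry): the benzylic ylides of the C2‑symmetric thiolanes are taken to react through the same face as in their additions to aldehydes, so that the (2R,5R) salt gives 2R and the (2S,5S) salts give 2S; if the sense were the reverse, the two sulfide enantiomers would change places.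

Abbreviations in names:
- TIPS = triisopropylsilyl.
- ArE = 3‑methoxy‑4‑(TIPS‑oxy)phenyl.
- Ar(DE) = (2R,3S)‑7‑methoxy‑2‑ArE‑3‑[(TIPS‑oxy)methyl]‑2,3‑dihydrobenzofuran‑5‑yl.
- Ar(CDE) = (2S,3R)‑7‑methoxy‑2‑Ar(DE)‑3‑[(TIPS‑oxy)methyl]‑2,3‑dihydrobenzofuran‑5‑yl.
- Ar(BCDE) = (2S,3R)‑7‑methoxy‑2‑Ar(CDE)‑3‑[(TIPS‑oxy)methyl]‑2,3‑dihydrobenzofuran‑5‑yl.

## Steps

Step 1
Reactants: 1 methyl vanillate
Product: 2 methyl 3-bromo-4-hydroxy-5-methoxybenzoate
Conditions: Br2, AcOH, rt
Reagents that add atoms: bromine, BrBr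
Why: Electrophilic aromatic bromination; the phenol directs to its single free ortho position because the para position carries the ester.

Step 2
Reactants: 2 methyl 3-bromo-4-hydroxy-5-methoxybenzoate
Product: 3 methyl 4-hydroxy-3-methoxy-5-vinylbenzoate
Conditions: vinylboronic acid pinacol ester, PdCl2(dppf) (cat.), K2CO3, dioxane/H2O, 85 °C
Reagents that add atoms: vinylboronic acid pinacol ester, C=CB1OC(C)(C)C(C)(C)O1
Why: Suzuki–Miyaura coupling of the aryl bromide; the free phenol is tolerated as its phenoxide under aqueous carbonate.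

Step 3
Reactants: 3 methyl 4-hydroxy-3-methoxy-5-vinylbenzoate
Product: 4 methyl 3-(1,2-dihydroxyethyl)-4-hydroxy-5-methoxybenzoate (racemic)
Conditions: K2OsO4·2H2O (cat.), N-methylmorpholine N-oxide, acetone/H2O, rt
Reagents that add atoms: N-methylmorpholine N-oxide, C[N+]1([O-])CCOCC1; water, O
Why: Upjohn dihydroxylation of the styrene; the diol may be racemic because its benzylic carbon becomes trigonal in the quinone methide.

Step 4
Reactants: 4 methyl 3-(1,2-dihydroxyethyl)-4-hydroxy-5-methoxybenzoate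
Product: 5 methyl 4-hydroxy-3-[1-hydroxy-2-(TIPS-oxy)ethyl]-5-methoxybenzoate (racemic)
Conditions: TIPSCl (1.05 equiv), imidazole, CH2Cl2, 0 °C
Reagents that add atoms: chlorotriisopropylsilane, CC(C)[Si](Cl)(C(C)C)C(C)C
Why: Selective silylation of the primary alcohol; the bulky chlorosilane should leave the secondary benzylic alcohol and the doubly ortho-substituted, ester-deactivated phenol largely untouched, and any aryl silyl ether formed is cleaved back with K2CO3/MeOH.

Step 5
Reactants: 5 methyl 4-hydroxy-3-[1-hydroxy-2-(TIPS-oxy)ethyl]-5-methoxybenzoate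
Product: 6 methyl 4-hydroxy-3-methoxy-5-[1-(p-tolylsulfonyl)-2-(TIPS-oxy)ethyl]benzoate (racemic)
Conditions: p-TolSO2H (freshly prepared, 2 equiv), CH2Cl2, rt
Reagents that add atoms: p-toluenesulfinic acid, Cc1ccc(cc1)S(O)=O
Why: Acid-promoted benzylic substitution: the o-hydroxybenzyl alcohol loses water and the resulting cation, stabilised by the ortho oxygen, is captured at sulfur by the sulfinate to give the sulfone. The TIPS ether tolerates the weak acid.

Step 6
Reactants: 7 vanillin
Product: 8 3-methoxy-4-(TIPS-oxy)benzaldehyde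
Conditions: TIPSCl, imidazole, DMF, rt
Reagents that add atoms: chlorotriisopropylsilane, CC(C)[Si](Cl)(C(C)C)C(C)C
Why: Phenol silylation; TIPS is chosen so that the aryl ether para to the later sulfonium carbon survives carbonate base.

Step 7
Reactants: 8 3-methoxy-4-(TIPS-oxy)benzaldehyde
Product: 9 [3-methoxy-4-(TIPS-oxy)phenyl]methanol
Conditions: NaBH4, MeOH, 0 °C
Reagents that add atoms: none
Why: Borohydride reduction of the aldehyde; the aryl silyl ether is stable to NaBH4 in cold methanol.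

Step 8
Reactants: 9 [3-methoxy-4-(TIPS-oxy)phenyl]methanol
Product: 10 4-(bromomethyl)-2-methoxy-1-(TIPS-oxy)benzene
Conditions: CBr4, PPh3, CH2Cl2, 0 °C; used crude
Reagents that add atoms: carbon tetrabromide, BrC(Br)(Br)Br
Why: Appel bromination under neutral conditions; the electron-rich benzylic bromide is used at once without chromatography.

Step 9
Reactants: 11 (2S,5S)-hexane-2,5-diol
Product: 12 (2S,5S)-hexane-2,5-diyl dimethanesulfonate
Conditions: MsCl, Et3N, CH2Cl2, 0 °C
Reagents that add atoms: methanesulfonyl chloride, CS(Cl)(=O)=O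
Why: Mesylation of both secondary alcohols with retention, which prepares the double inversion.

Step 10
Reactants: 12 (2S,5S)-hexane-2,5-diyl dimethanesulfonate
Product: 13 (2R,5R)-2,5-dimethylthiolane
Conditions: Na2S·9H2O, DMSO, rt
Reagents that add atoms: sodium sulfide, [Na+].[Na+].[S-2]
Why: Double SN2 displacement by sulfide closes the thiolane with inversion at both carbons, which turns the (2S,5S) diol into the (2R,5R) sulfide.

Step 11
Reactants: 10 4-(bromomethyl)-2-methoxy-1-(TIPS-oxy)benzene, 13 (2R,5R)-2,5-dimethylthiolane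
Product: 14 (2R,5R)-1-[3-methoxy-4-(TIPS-oxy)benzyl]-2,5-dimethylthiolan-1-ium tetrafluoroborate
Conditions: AgBF4, CH2Cl2, −20 °C → rt, dark
Reagents that add atoms: silver tetrafluoroborate, [Ag+].F[B-](F)(F)F
Why: S-Alkylation of the sulfide by the benzylic bromide, driven by precipitation of AgBr; the C2 symmetry of the sulfide allows only one sulfonium salt.

Step 12
Reactants: 6 methyl 4-hydroxy-3-methoxy-5-[1-(p-tolylsulfonyl)-2-(TIPS-oxy)ethyl]benzoate, 14 (2R,5R)-1-[3-methoxy-4-(TIPS-oxy)benzyl]-2,5-dimethylthiolan-1-ium tetrafluoroborate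
Product: 18 methyl (2R,3S)-7-methoxy-2-[3-methoxy-4-(TIPS-oxy)phenyl]-3-[(TIPS-oxy)methyl]-2,3-dihydrobenzofuran-5-carboxylate, via o-quinone methide 15 (not isolated), via sulfonium ylide 16 (not isolated), via betaine 17 (not isolated)
Conditions: Cs2CO3 (3 equiv), 14 (1.5 equiv), CH2Cl2/MeCN, −20 → 0 °C, 6 added slowly
Reagents that add atoms: none
Why: Proposed new method: Cs2CO3 deprotonates the phenol of 6, whose phenoxide expels p-toluenesulfinate to give (E)-o-quinone methide 15, and deprotonates 14 at the benzylic carbon to give ylide 16; the ylide carbon adds to the exocyclic methide carbon (C2–C3), ring D re-aromatises to phenoxide betaine 17, and the phenoxide displaces the thiolane from the benzylic carbon (O–C2). The closest known reaction types are the (4+1) annulation of o-quinone methides released from 2-(1-tosylalkyl)phenols with carbonyl-stabilised sulfonium ylides and, for the chiral component, the epoxidation of aldehydes by benzylic ylides of the same C2-symmetric thiolane; an alkyl-substituted methide has not been combined with such a semi-stabilised chiral ylide. The dihydrofuran ring closes 5-exo-tet with inversion at the ylide carbon. C2 is set by the sulfide: its symmetry allows one kind of ylide only, the methyl group cis to the ylide carbon screens one face, and attack through the open face followed by inversion should give 2R. C3 follows from the trans preference: the addition is driven by aromatisation and is unlikely to revert, so trans has to be decided in the C–C bond-forming transition state, where the thiolanium group and ring E turn away from the silyloxymethyl arm of the E-methide and only that adduct reaches the closing geometry without eclipsing the two substituents. The step needs the ylide to add faster than 15 tautomerises to a vinyl phenol; the para ester raises the electrophilicity of the methide, 14 is used in excess, and 6 is added slowly so that the methide never accumulates. The TIPS ether para to the sulfonium carbon is chosen because loss of a smaller silyl group under carbonate would turn 14 into a p-quinone methide.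

Step 13
Reactants: 18 Ar(DE)–CO2Me
Product: 19 Ar(DE)–CH2OH ([(2R,3S)-7-methoxy-2-ArE-3-[(TIPS-oxy)methyl]-2,3-dihydrobenzofuran-5-yl]methanol)
Conditions: i-Bu2AlH, CH2Cl2, −78 → −40 °C
Reagents that add atoms: none
Why: Ester reduction with i-Bu2AlH at low temperature; the silyl ethers and the benzylic ether of the dihydrobenzofuran are inert.

Step 14
Reactants: 19 Ar(DE)–CH2OH
Product: 20 Ar(DE)–CH2Br
Conditions: CBr4, PPh3, CH2Cl2, −20 → 0 °C; used crude
Reagents that add atoms: carbon tetrabromide, BrC(Br)(Br)Br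
Why: Appel bromination; the 3,4-dioxygenated benzylic bromide is labile and is carried on without chromatography.

Step 15
Reactants: 21 (2R,5R)-hexane-2,5-diol
Product: 22 (2R,5R)-hexane-2,5-diyl dimethanesulfonate
Conditions: MsCl, Et3N, CH2Cl2, 0 °C
Reagents that add atoms: methanesulfonyl chloride, CS(Cl)(=O)=O
Why: Mesylation with retention, as in step 9, in the mirror-image series.

Step 16
Reactants: 22 (2R,5R)-hexane-2,5-diyl dimethanesulfonate
Product: 23 (2S,5S)-2,5-dimethylthiolane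
Conditions: Na2S·9H2O, DMSO, rt
Reagents that add atoms: sodium sulfide, [Na+].[Na+].[S-2]
Why: Double SN2 ring closure with inversion at both carbons gives the (2S,5S) sulfide needed for units 2 and 1.

Step 17
Reactants: 20 Ar(DE)–CH2Br, 23 (2S,5S)-2,5-dimethylthiolane
Product: 24 (2S,5S)-1-[Ar(DE)-methyl]-2,5-dimethylthiolan-1-ium tetrafluoroborate
Conditions: AgBF4, CH2Cl2, −20 °C → rt, dark
Reagents that add atoms: silver tetrafluoroborate, [Ag+].F[B-](F)(F)F
Why: Sulfonium salt formation as in step 11; the (2S,5S) sulfide programmes the opposite sense for unit 2.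

Step 18
Reactants: 24 (2S,5S)-1-[Ar(DE)-methyl]-2,5-dimethylthiolan-1-ium tetrafluoroborate, 6 methyl 4-hydroxy-3-methoxy-5-[1-(p-tolylsulfonyl)-2-(TIPS-oxy)ethyl]benzoate
Product: 27 Ar(CDE)–CO2Me, via sulfonium ylide 25 (not isolated), via betaine 26 (not isolated)
Conditions: Cs2CO3, CH2Cl2/MeCN, −20 → 0 °C, 6 (2 equiv) added in portions
Reagents that add atoms: none
Why: Proposed new method: the mechanism is that of step 12 (sulfone 6 again releases the transient methide 15 described there, salt 24 gives ylide 25, conjugate addition leads to betaine 26, and 5-exo-tet closure with inversion follows), and the closest known reaction type is again the (4+1) annulation of in situ o-quinone methides with stabilised sulfonium ylides; the mirror-image sulfide should now give 2S,3R. The existing centres of unit 3 lie beyond an arene and should not influence the new ones, so a minor-face addition would appear as a separable diastereomer; the cheap sulfone 6 is the component used in excess here.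

Step 19
Reactants: 27 Ar(CDE)–CO2Me
Product: 28 Ar(CDE)–CH2OH
Conditions: i-Bu2AlH, CH2Cl2, −78 → −40 °C
Reagents that add atoms: none
Why: Ester reduction as in step 13.

Step 20
Reactants: 28 Ar(CDE)–CH2OH
Product: 29 Ar(CDE)–CH2Br
Conditions: CBr4, PPh3, CH2Cl2, −20 → 0 °C; used crude
Reagents that add atoms: carbon tetrabromide, BrC(Br)(Br)Br
Why: Appel bromination as in step 14.

Step 21
Reactants: 29 Ar(CDE)–CH2Br, 23 (2S,5S)-2,5-dimethylthiolane
Product: 30 (2S,5S)-1-[Ar(CDE)-methyl]-2,5-dimethylthiolan-1-ium tetrafluoroborate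
Conditions: AgBF4, CH2Cl2, −20 °C → rt, dark
Reagents that add atoms: silver tetrafluoroborate, [Ag+].F[B-](F)(F)F
Why: Sulfonium salt formation as in step 17; unit 1 has the same sense as unit 2, so the same sulfide is used.

Step 22
Reactants: 30 (2S,5S)-1-[Ar(CDE)-methyl]-2,5-dimethylthiolan-1-ium tetrafluoroborate, 6 methyl 4-hydroxy-3-methoxy-5-[1-(p-tolylsulfonyl)-2-(TIPS-oxy)ethyl]benzoate
Product: 33 Ar(BCDE)–CO2Me, via sulfonium ylide 31 (not isolated), via betaine 32 (not isolated)
Conditions: Cs2CO3, CH2Cl2/MeCN, −20 → 0 °C, 6 (2 equiv) added in portions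
Reagents that add atoms: none
Why: Proposed new method: third use of the annulation of step 12, by the same mechanism (sulfone 6 once more releases the transient methide 15, which is intercepted by ylide 31 to give betaine 32 before 5-exo-tet closure) and with the same closest known reaction type (annulation of in situ o-quinone methides with stabilised sulfonium ylides); the (2S,5S) sulfide should set 2S,3R in unit 1, and the ester that remains on ring B is the handle for the tetrahydrofuran.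

Step 23
Reactants: 33 Ar(BCDE)–CO2Me
Product: 34 Ar(BCDE)–CH2OH
Conditions: i-Bu2AlH, CH2Cl2, −78 → −40 °C
Reagents that add atoms: none
Why: Ester reduction as in step 13.

Step 24
Reactants: 34 Ar(BCDE)–CH2OH
Product: 35 Ar(BCDE)–CHO
Conditions: MnO2, CH2Cl2, rt
Reagents that add atoms: none
Why: MnO2 oxidises the electron-rich benzylic alcohol selectively to the aldehyde and leaves silyl ethers and benzylic ethers alone.

Step 25
Reactants: 36 3-(4-hydroxy-3-methoxyphenyl)propanoic acid
Product: 38 3-[3-methoxy-4-(TIPS-oxy)phenyl]propanoic acid, via bis-silylated acid 37 (not isolated)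
Conditions: TIPSCl (2.3 equiv), imidazole, DMF, rt; then AcOH/THF/H2O, rt
Reagents that add atoms: chlorotriisopropylsilane, CC(C)[Si](Cl)(C(C)C)C(C)C
Why: Exhaustive silylation followed by selective hydrolysis of the labile silyl ester, which leaves the aryl TIPS ether.

Step 26
Reactants: 38 3-[3-methoxy-4-(TIPS-oxy)phenyl]propanoic acid, 39 (R)-4-benzyloxazolidin-2-one
Product: 41 (R)-4-benzyl-3-{3-[3-methoxy-4-(TIPS-oxy)phenyl]propanoyl}oxazolidin-2-one, via mixed pivalic anhydride 40 (not isolated)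
Conditions: t-BuCOCl, Et3N, THF, −20 °C; then LiCl, 39, rt
Reagents that add atoms: none
Why: N-Acylation of the oxazolidinone through the mixed pivalic anhydride; attack occurs at the less hindered carbonyl.

Step 27
Reactants: 41 (R)-4-benzyl-3-{3-[3-methoxy-4-(TIPS-oxy)phenyl]propanoyl}oxazolidin-2-one
Product: 43 (R)-4-benzyl-3-{(S)-4-tert-butoxy-2-[3-methoxy-4-(TIPS-oxy)benzyl]-4-oxobutanoyl}oxazolidin-2-one, via sodium enolate 42 (not isolated)
Conditions: NaN(SiMe3)2, THF, −78 °C; BrCH2CO2t-Bu, −78 → −40 °C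
Reagents that add atoms: tert-butyl bromoacetate, BrCC(=O)OC(C)(C)C
Why: Oxazolidinone-directed alkylation of the chelated Z-enolate; the benzyl group of the (R)-auxiliary screens one face, so the bromoacetate enters from the other and sets the (S) centre that becomes C8'.

Step 28
Reactants: 43 (R)-4-benzyl-3-{(S)-4-tert-butoxy-2-[3-methoxy-4-(TIPS-oxy)benzyl]-4-oxobutanoyl}oxazolidin-2-one
Product: 45 (S)-4-[3-methoxy-4-(TIPS-oxy)benzyl]dihydrofuran-2(3H)-one, via hydroxy ester 44 (not isolated)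
Conditions: NaBH4, THF/H2O, 0 °C → rt; then TsOH·H2O (cat.), toluene, 50 °C
Reagents that add atoms: none
Why: Reductive removal of the auxiliary gives the primary alcohol without reducing the tert-butyl ester, and acid-catalysed lactonisation with loss of tert-butanol gives the (S)-lactone; the stereocentre is not epimerised in either stage.

Step 29
Reactants: 45 (S)-4-[3-methoxy-4-(TIPS-oxy)benzyl]dihydrofuran-2(3H)-one, 35 Ar(BCDE)–CHO
Product: 47 (3R,4S)-3-[hydroxy(Ar(BCDE))methyl]-4-[3-methoxy-4-(TIPS-oxy)benzyl]dihydrofuran-2(3H)-one (both carbinol epimers), via lithium enolate 46 (not isolated)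
Conditions: LiN(i-Pr)2, THF, −78 °C, 45 (1.5 equiv); then 35, −78 °C; AcOH quench
Reagents that add atoms: none
Why: Aldol addition of the lactone lithium enolate to the non-enolisable aldehyde; the aldehyde enters anti to the benzyl group, which sets C8 trans to C8' on the lactone. The carbinol carbon C7 forms as a mixture that converges in step 31.

Step 30
Reactants: 47 (3R,4S)-3-[hydroxy(Ar(BCDE))methyl]-4-[3-methoxy-4-(TIPS-oxy)benzyl]dihydrofuran-2(3H)-one
Product: 48 (2S,3S)-2-[hydroxy(Ar(BCDE))methyl]-3-[3-methoxy-4-(TIPS-oxy)benzyl]butane-1,4-diol (both carbinol epimers)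
Conditions: LiBH4, MeOH (2 equiv), THF, 0 °C → rt
Reagents that add atoms: none
Why: Hydride reduction of the lactone to the 1,4-diol; LiBH4 is mild enough for the aryl silyl ethers, and the low temperature limits retro-aldol cleavage.

Step 31
Reactants: 48 (2S,3S)-2-[hydroxy(Ar(BCDE))methyl]-3-[3-methoxy-4-(TIPS-oxy)benzyl]butane-1,4-diol
Product: 49 {(2R,3S,4S)-2-Ar(BCDE)-4-[3-methoxy-4-(TIPS-oxy)benzyl]tetrahydrofuran-3-yl}methanol
Conditions: camphorsulfonic acid (10 mol%), CH2Cl2, 0 °C, short; Et3N quench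
Reagents that add atoms: none
Why: Acid-catalysed cycloetherification: the benzylic alcohol para to the ring oxygen of unit 1 ionises and the C9' hydroxyl closes the five-membered ring, so both C7 epimers converge on the isomer with the aryl group trans to the two cis substituents at C8 and C8' (7R). The step is run cold, briefly and with catalytic acid so that the new ether does not re-ionise towards Friedel–Crafts attack by ring A or opening of the dihydrobenzofurans.

Step 32
Reactants: 49 {(2R,3S,4S)-2-Ar(BCDE)-4-[3-methoxy-4-(TIPS-oxy)benzyl]tetrahydrofuran-3-yl}methanol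
Product: 50 CNP0267891.2
Conditions: Bu4NF, AcOH (1:1), THF, 0 °C → rt
Reagents that add atoms: none
Why: Fluoride cleaves the three primary and two aryl TIPS ethers; buffering with acetic acid keeps the free guaiacyl phenols away from base-induced p-quinone methide chemistry.

## Compound list

1 | methyl vanillate (methyl 4-hydroxy-3-methoxybenzoate) | COC(=O)c1ccc(O)c(OC)c1 | starting material
2 | methyl 3-bromo-4-hydroxy-5-methoxybenzoate | COC(=O)c1cc(OC)c(O)c(Br)c1 | intermediate
3 | methyl 4-hydroxy-3-methoxy-5-vinylbenzoate | COC(=O)c1cc(OC)c(O)c(C=C)c1 | intermediate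
4 | methyl 3-(1,2-dihydroxyethyl)-4-hydroxy-5-methoxybenzoate (racemic) | COC(=O)c1cc(OC)c(O)c(c1)C(O)CO | intermediate
5 | methyl 4-hydroxy-3-[1-hydroxy-2-(triisopropylsilyloxy)ethyl]-5-methoxybenzoate (racemic) | COC(=O)c1cc(OC)c(O)c(c1)C(O)CO[Si](C(C)C)(C(C)C)C(C)C | intermediate
6 | methyl 4-hydroxy-3-methoxy-5-[1-(p-tolylsulfonyl)-2-(triisopropylsilyloxy)ethyl]benzoate (racemic) | COC(=O)c1cc(OC)c(O)c(c1)C(CO[Si](C(C)C)(C(C)C)C(C)C)S(=O)(=O)c1ccc(C)cc1 | intermediate
7 | vanillin | COc1cc(C=O)ccc1O | starting material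
8 | 3-methoxy-4-(triisopropylsilyloxy)benzaldehyde | COc1cc(C=O)ccc1O[Si](C(C)C)(C(C)C)C(C)C | intermediate
9 | [3-methoxy-4-(triisopropylsilyloxy)phenyl]methanol | COc1cc(CO)ccc1O[Si](C(C)C)(C(C)C)C(C)C | intermediate
10 | 4-(bromomethyl)-2-methoxy-1-(triisopropylsilyloxy)benzene | COc1cc(CBr)ccc1O[Si](C(C)C)(C(C)C)C(C)C | intermediate
11 | (2S,5S)-hexane-2,5-diol | C[C@H](O)CC[C@H](C)O | starting material
12 | (2S,5S)-hexane-2,5-diyl dimethanesulfonate | C[C@H](OS(C)(=O)=O)CC[C@H](C)OS(C)(=O)=O | intermediate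
13 | (2R,5R)-2,5-dimethylthiolane | C[C@@H]1CC[C@@H](C)S1 | intermediate
14 | (2R,5R)-1-[3-methoxy-4-(triisopropylsilyloxy)benzyl]-2,5-dimethylthiolan-1-ium tetrafluoroborate | C[C@@H]1CC[C@@H](C)[S+]1Cc1ccc(O[Si](C(C)C)(C(C)C)C(C)C)c(OC)c1.F[B-](F)(F)F | intermediate
15 | methyl (3E)-5-methoxy-4-oxo-3-[2-(triisopropylsilyloxy)ethylidene]cyclohexa-1,5-diene-1-carboxylate (o-quinone methide) | COC(=O)C1=C/C(=C\CO[Si](C(C)C)(C(C)C)C(C)C)C(=O)C(OC)=C1 | intermediate
16 | (2R,5R)-2,5-dimethylthiolan-1-ium [3-methoxy-4-(triisopropylsilyloxy)phenyl]methylide | C[C@@H]1CC[C@@H](C)[S+]1[CH-]c1ccc(O[Si](C(C)C)(C(C)C)C(C)C)c(OC)c1 | intermediate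
17 | betaine: 2-methoxy-4-(methoxycarbonyl)-6-{(2S,3S)-3-[(2R,5R)-2,5-dimethylthiolan-1-ium-1-yl]-3-ArE-1-(triisopropylsilyloxy)propan-2-yl}phenolate | COC(=O)c1cc(OC)c([O-])c(c1)[C@@H](CO[Si](C(C)C)(C(C)C)C(C)C)[C@@H](c1ccc(O[Si](C(C)C)(C(C)C)C(C)C)c(OC)c1)[S+]1[C@H](C)CC[C@H]1C | intermediate
18 | methyl (2R,3S)-7-methoxy-2-[3-methoxy-4-(triisopropylsilyloxy)phenyl]-3-[(triisopropylsilyloxy)methyl]-2,3-dihydrobenzofuran-5-carboxylate, Ar(DE)–CO2Me | COC(=O)c1cc(OC)c2c(c1)[C@@H](CO[Si](C(C)C)(C(C)C)C(C)C)[C@H](c1ccc(O[Si](C(C)C)(C(C)C)C(C)C)c(OC)c1)O2 | intermediate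
19 | Ar(DE)–CH2OH | OCc1cc(OC)c2c(c1)[C@@H](CO[Si](C(C)C)(C(C)C)C(C)C)[C@H](c1ccc(O[Si](C(C)C)(C(C)C)C(C)C)c(OC)c1)O2 | intermediate
20 | Ar(DE)–CH2Br | BrCc1cc(OC)c2c(c1)[C@@H](CO[Si](C(C)C)(C(C)C)C(C)C)[C@H](c1ccc(O[Si](C(C)C)(C(C)C)C(C)C)c(OC)c1)O2 | intermediate
21 | (2R,5R)-hexane-2,5-diol | C[C@@H](O)CC[C@@H](C)O | starting material
22 | (2R,5R)-hexane-2,5-diyl dimethanesulfonate | C[C@@H](OS(C)(=O)=O)CC[C@@H](C)OS(C)(=O)=O | intermediate
23 | (2S,5S)-2,5-dimethylthiolane | C[C@H]1CC[C@H](C)S1 | intermediate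
24 | (2S,5S)-1-[Ar(DE)-methyl]-2,5-dimethylthiolan-1-ium tetrafluoroborate | C[C@H]1CC[C@H](C)[S+]1Cc1cc(OC)c2c(c1)[C@@H](CO[Si](C(C)C)(C(C)C)C(C)C)[C@H](c1ccc(O[Si](C(C)C)(C(C)C)C(C)C)c(OC)c1)O2.F[B-](F)(F)F | intermediate
25 | (2S,5S)-2,5-dimethylthiolan-1-ium Ar(DE)-methylide | C[C@H]1CC[C@H](C)[S+]1[CH-]c1cc(OC)c2c(c1)[C@@H](CO[Si](C(C)C)(C(C)C)C(C)C)[C@H](c1ccc(O[Si](C(C)C)(C(C)C)C(C)C)c(OC)c1)O2 | intermediate
26 | betaine: 2-methoxy-4-(methoxycarbonyl)-6-{(2R,3R)-3-[(2S,5S)-2,5-dimethylthiolan-1-ium-1-yl]-3-Ar(DE)-1-(triisopropylsilyloxy)propan-2-yl}phenolate | COC(=O)c1cc(OC)c([O-])c(c1)[C@H](CO[Si](C(C)C)(C(C)C)C(C)C)[C@H](c1cc(OC)c2c(c1)[C@@H](CO[Si](C(C)C)(C(C)C)C(C)C)[C@H](c1ccc(O[Si](C(C)C)(C(C)C)C(C)C)c(OC)c1)O2)[S+]1[C@@H](C)CC[C@@H]1C | intermediate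
27 | Ar(CDE)–CO2Me, methyl (2S,3R)-7-methoxy-2-Ar(DE)-3-[(triisopropylsilyloxy)methyl]-2,3-dihydrobenzofuran-5-carboxylate | COC(=O)c1cc(OC)c2c(c1)[C@H](CO[Si](C(C)C)(C(C)C)C(C)C)[C@@H](c1cc(OC)c3c(c1)[C@@H](CO[Si](C(C)C)(C(C)C)C(C)C)[C@H](c1ccc(O[Si](C(C)C)(C(C)C)C(C)C)c(OC)c1)O3)O2 | intermediate
28 | Ar(CDE)–CH2OH | OCc1cc(OC)c2c(c1)[C@H](CO[Si](C(C)C)(C(C)C)C(C)C)[C@@H](c1cc(OC)c3c(c1)[C@@H](CO[Si](C(C)C)(C(C)C)C(C)C)[C@H](c1ccc(O[Si](C(C)C)(C(C)C)C(C)C)c(OC)c1)O3)O2 | intermediate
29 | Ar(CDE)–CH2Br | BrCc1cc(OC)c2c(c1)[C@H](CO[Si](C(C)C)(C(C)C)C(C)C)[C@@H](c1cc(OC)c3c(c1)[C@@H](CO[Si](C(C)C)(C(C)C)C(C)C)[C@H](c1ccc(O[Si](C(C)C)(C(C)C)C(C)C)c(OC)c1)O3)O2 | intermediate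
30 | (2S,5S)-1-[Ar(CDE)-methyl]-2,5-dimethylthiolan-1-ium tetrafluoroborate | C[C@H]1CC[C@H](C)[S+]1Cc1cc(OC)c2c(c1)[C@H](CO[Si](C(C)C)(C(C)C)C(C)C)[C@@H](c1cc(OC)c3c(c1)[C@@H](CO[Si](C(C)C)(C(C)C)C(C)C)[C@H](c1ccc(O[Si](C(C)C)(C(C)C)C(C)C)c(OC)c1)O3)O2.F[B-](F)(F)F | intermediate
31 | (2S,5S)-2,5-dimethylthiolan-1-ium Ar(CDE)-methylide | C[C@H]1CC[C@H](C)[S+]1[CH-]c1cc(OC)c2c(c1)[C@H](CO[Si](C(C)C)(C(C)C)C(C)C)[C@@H](c1cc(OC)c3c(c1)[C@@H](CO[Si](C(C)C)(C(C)C)C(C)C)[C@H](c1ccc(O[Si](C(C)C)(C(C)C)C(C)C)c(OC)c1)O3)O2 | intermediate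
32 | betaine: 2-methoxy-4-(methoxycarbonyl)-6-{(2R,3R)-3-[(2S,5S)-2,5-dimethylthiolan-1-ium-1-yl]-3-Ar(CDE)-1-(triisopropylsilyloxy)propan-2-yl}phenolate | COC(=O)c1cc(OC)c([O-])c(c1)[C@H](CO[Si](C(C)C)(C(C)C)C(C)C)[C@H](c1cc(OC)c2c(c1)[C@H](CO[Si](C(C)C)(C(C)C)C(C)C)[C@@H](c1cc(OC)c3c(c1)[C@@H](CO[Si](C(C)C)(C(C)C)C(C)C)[C@H](c1ccc(O[Si](C(C)C)(C(C)C)C(C)C)c(OC)c1)O3)O2)[S+]1[C@@H](C)CC[C@@H]1C | intermediate
33 | Ar(BCDE)–CO2Me, methyl (2S,3R)-7-methoxy-2-Ar(CDE)-3-[(triisopropylsilyloxy)methyl]-2,3-dihydrobenzofuran-5-carboxylate | COC(=O)c1cc(OC)c2c(c1)[C@H](CO[Si](C(C)C)(C(C)C)C(C)C)[C@@H](c1cc(OC)c3c(c1)[C@H](CO[Si](C(C)C)(C(C)C)C(C)C)[C@@H](c1cc(OC)c4c(c1)[C@@H](CO[Si](C(C)C)(C(C)C)C(C)C)[C@H](c1ccc(O[Si](C(C)C)(C(C)C)C(C)C)c(OC)c1)O4)O3)O2 | intermediate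
34 | Ar(BCDE)–CH2OH | OCc1cc(OC)c2c(c1)[C@H](CO[Si](C(C)C)(C(C)C)C(C)C)[C@@H](c1cc(OC)c3c(c1)[C@H](CO[Si](C(C)C)(C(C)C)C(C)C)[C@@H](c1cc(OC)c4c(c1)[C@@H](CO[Si](C(C)C)(C(C)C)C(C)C)[C@H](c1ccc(O[Si](C(C)C)(C(C)C)C(C)C)c(OC)c1)O4)O3)O2 | intermediate
35 | Ar(BCDE)–CHO | O=Cc1cc(OC)c2c(c1)[C@H](CO[Si](C(C)C)(C(C)C)C(C)C)[C@@H](c1cc(OC)c3c(c1)[C@H](CO[Si](C(C)C)(C(C)C)C(C)C)[C@@H](c1cc(OC)c4c(c1)[C@@H](CO[Si](C(C)C)(C(C)C)C(C)C)[C@H](c1ccc(O[Si](C(C)C)(C(C)C)C(C)C)c(OC)c1)O4)O3)O2 | intermediate
36 | 3-(4-hydroxy-3-methoxyphenyl)propanoic acid | OC(=O)CCc1ccc(O)c(OC)c1 | starting material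
37 | triisopropylsilyl 3-[3-methoxy-4-(triisopropylsilyloxy)phenyl]propanoate | CC(C)[Si](OC(=O)CCc1ccc(O[Si](C(C)C)(C(C)C)C(C)C)c(OC)c1)(C(C)C)C(C)C | intermediate
38 | 3-[3-methoxy-4-(triisopropylsilyloxy)phenyl]propanoic acid | OC(=O)CCc1ccc(O[Si](C(C)C)(C(C)C)C(C)C)c(OC)c1 | intermediate
39 | (R)-4-benzyloxazolidin-2-one | O=C1N[C@H](Cc2ccccc2)CO1 | starting material
40 | 3-[3-methoxy-4-(triisopropylsilyloxy)phenyl]propanoic pivalic anhydride | CC(C)(C)C(=O)OC(=O)CCc1ccc(O[Si](C(C)C)(C(C)C)C(C)C)c(OC)c1 | intermediate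
41 | (R)-4-benzyl-3-{3-[3-methoxy-4-(triisopropylsilyloxy)phenyl]propanoyl}oxazolidin-2-one | O=C(CCc1ccc(O[Si](C(C)C)(C(C)C)C(C)C)c(OC)c1)N1[C@H](Cc2ccccc2)COC1=O | intermediate
42 | sodium (Z)-enolate of 41 | [Na+].[O-]/C(=C\Cc1ccc(O[Si](C(C)C)(C(C)C)C(C)C)c(OC)c1)N1[C@H](Cc2ccccc2)COC1=O | intermediate
43 | (R)-4-benzyl-3-{(S)-4-tert-butoxy-2-[3-methoxy-4-(triisopropylsilyloxy)benzyl]-4-oxobutanoyl}oxazolidin-2-one | O=C([C@@H](Cc1ccc(O[Si](C(C)C)(C(C)C)C(C)C)c(OC)c1)CC(=O)OC(C)(C)C)N1[C@H](Cc2ccccc2)COC1=O | intermediate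
44 | tert-butyl (S)-4-hydroxy-3-[3-methoxy-4-(triisopropylsilyloxy)benzyl]butanoate | OC[C@@H](Cc1ccc(O[Si](C(C)C)(C(C)C)C(C)C)c(OC)c1)CC(=O)OC(C)(C)C | intermediate
45 | (S)-4-[3-methoxy-4-(triisopropylsilyloxy)benzyl]dihydrofuran-2(3H)-one | O=C1C[C@H](Cc2ccc(O[Si](C(C)C)(C(C)C)C(C)C)c(OC)c2)CO1 | intermediate
46 | lithium enolate of 45 | [Li+].[O-]C1=C[C@H](Cc2ccc(O[Si](C(C)C)(C(C)C)C(C)C)c(OC)c2)CO1 | intermediate
47 | (3R,4S)-3-[hydroxy(Ar(BCDE))methyl]-4-[3-methoxy-4-(triisopropylsilyloxy)benzyl]dihydrofuran-2(3H)-one (carbinol epimers) | O=C1OC[C@@H](Cc2ccc(O[Si](C(C)C)(C(C)C)C(C)C)c(OC)c2)[C@@H]1C(O)c1cc(OC)c2c(c1)[C@H](CO[Si](C(C)C)(C(C)C)C(C)C)[C@@H](c1cc(OC)c3c(c1)[C@H](CO[Si](C(C)C)(C(C)C)C(C)C)[C@@H](c1cc(OC)c4c(c1)[C@@H](CO[Si](C(C)C)(C(C)C)C(C)C)[C@H](c1ccc(O[Si](C(C)C)(C(C)C)C(C)C)c(OC)c1)O4)O3)O2 | intermediate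
48 | (2S,3S)-2-[hydroxy(Ar(BCDE))methyl]-3-[3-methoxy-4-(triisopropylsilyloxy)benzyl]butane-1,4-diol (carbinol epimers) | OC[C@@H](Cc1ccc(O[Si](C(C)C)(C(C)C)C(C)C)c(OC)c1)[C@@H](CO)C(O)c1cc(OC)c2c(c1)[C@H](CO[Si](C(C)C)(C(C)C)C(C)C)[C@@H](c1cc(OC)c3c(c1)[C@H](CO[Si](C(C)C)(C(C)C)C(C)C)[C@@H](c1cc(OC)c4c(c1)[C@@H](CO[Si](C(C)C)(C(C)C)C(C)C)[C@H](c1ccc(O[Si](C(C)C)(C(C)C)C(C)C)c(OC)c1)O4)O3)O2 | intermediate
49 | {(2R,3S,4S)-2-Ar(BCDE)-4-[3-methoxy-4-(triisopropylsilyloxy)benzyl]tetrahydrofuran-3-yl}methanol | COc1cc(C[C@@H]2CO[C@@H](c3cc(OC)c4c(c3)[C@H](CO[Si](C(C)C)(C(C)C)C(C)C)[C@@H](c3cc(OC)c5c(c3)[C@H](CO[Si](C(C)C)(C(C)C)C(C)C)[C@@H](c3cc(OC)c6c(c3)[C@@H](CO[Si](C(C)C)(C(C)C)C(C)C)[C@H](c3ccc(O[Si](C(C)C)(C(C)C)C(C)C)c(OC)c3)O6)O5)O4)[C@@H]2CO)ccc1O[Si](C(C)C)(C(C)C)C(C)C | intermediate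
50 | CNP0267891.2, the fully desilylated form of 49 with the (7R,8S,8'S) tetrahydrofuran, units 1 and 2 (2S,3R) and unit 3 (2R,3S) | COc1cc(C[C@@H]2CO[C@@H](c3cc(OC)c4c(c3)[C@H](CO)[C@@H](c3cc(OC)c5c(c3)[C@H](CO)[C@@H](c3cc(OC)c6c(c3)[C@@H](CO)[C@H](c3ccc(O)c(OC)c3)O6)O5)O4)[C@@H]2CO)ccc1O | target

## Step count and least certain steps

Total step count: 32. Longest linear sequence: 20 steps, from methyl vanillate (steps 1–5, 12–14, 17–24, 29–32).

**Step 12 (key step, Proposed new method).** Three processes may defeat it.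
- Tautomerisation of the alkyl-substituted methide to a vinyl phenol may be faster than ylide addition, because the methide has acidic hydrogens next to the exocyclic carbon.
- Carbonate may deprotonate the electron-rich benzylic sulfonium salt only poorly, or the salt may pass its benzyl group to phenoxide or sulfinate, because such salts ionise easily.
- Facial control at the ylide or the trans preference may be incomplete, because the addition is irreversible and nothing corrects a wrong adduct.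

The fallback uses known chemistry (auxiliary-controlled syn aldol, reductive removal of the auxiliary, acid-mediated benzylic etherification); it sets out from styrene 3 and aldehyde 8 and returns at 18. Styrene 3 is protected as methoxymethyl ether F1 (MOMCl, i-Pr2NEt). F1 is hydroborated and oxidised to primary alcohol F2 (9-BBN; NaBO3·4H2O), and F2 is oxidised to arylacetic acid F3 (TEMPO, PhI(OAc)2, MeCN/H2O). F3 is coupled with oxazolidinone 39 through its mixed pivalic anhydride to give imide F4. The dibutylboron enolate of F4 (Bu2BOTf, i-Pr2NEt) adds to aldehyde 8 to give syn aldol F5, in which the auxiliary fixes the carbon that becomes C3. NaBH4 in THF/H2O removes the auxiliary without reducing the aryl ester and gives diol F6. Camphorsulfonic acid in MeOH cleaves the methoxymethyl ether and ionises the benzylic alcohol, and the phenol closes the ring anti to the hydroxymethyl group to give trans alcohol F7. TIPSCl and imidazole convert F7 into 18.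

**Step 18 (Proposed new method).** The risks of step 12 apply, with two additions. Salt 24 is now the valuable partner and cannot be used in excess, so decay of ylide 25 by ionisation or rearrangement costs advanced material. Addition through the minor ylide face now gives a diastereomer that has to be separated.

The fallback is the same known aldol sequence; it sets out from alcohol 19 (and acid F3 above) and returns at 27. MnO2 oxidises 19 to aldehyde F8. Acid F3 is coupled with (S)-4-benzyloxazolidin-2-one to give mirror-image imide F9. The boron aldol of F9 with F8 gives syn adduct F10, NaBH4 gives diol F11, and camphorsulfonic acid in MeOH gives trans alcohol F12. TIPSCl and imidazole silylate the free primary hydroxyl of F12, and any other primary hydroxyl set free by the acid, to give 27.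

**Step 22 (Proposed new method).** The same processes threaten the step, on the largest and most acid- and base-labile sulfonium salt of the route. In addition, low solubility may slow ylide formation below the rate at which the methide decays.

The fallback sets out from alcohol 28 and returns at 33. MnO2 gives aldehyde F13. The boron aldol with imide F9 gives syn adduct F14, NaBH4 gives diol F15, camphorsulfonic acid in MeOH gives trans alcohol F16, and TIPSCl with imidazole gives 33.

**Step 5.** The benzylic cation carries a silyloxymethyl group, so a 1,2-hydride shift towards the aldehyde oxidation level may outrun capture by sulfinate, and the acid may remove the silyl ether.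

The fallback avoids the cation; it sets out from 1 and returns at 6. A Mannich reaction of 1 with formaldehyde and dimethylamine gives aminomethyl phenol F17. Heating F17 with p-TolSO2Na replaces the amine by sulfinate and gives sulfone F18. The dianion of F18 (LiN(SiMe3)2, 2.2 equiv, THF, −78 °C) is hydroxymethylated with monomeric formaldehyde and quenched cold to give hydroxy sulfone F19. TIPSCl and imidazole at 0 °C silylate the primary alcohol to give 6.

**Step 31.** Under the acid the new benzylic ether may re-ionise and be captured irreversibly by ring A in a Friedel–Crafts closure. The C2–O bonds of the dihydrobenzofurans may open in the same way, and the trans selectivity at C7 may be incomplete.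

The fallback blocks the nucleophilic position of ring A; it sets out from lactone 45 (with aldehyde 35) and returns at 49. NBS brominates 45 para to the methoxy group to give bromo lactone F20. The aldol with 35 as in step 29 gives adduct F21, LiBH4 gives triol F22, and camphorsulfonic acid closes the ring to bromo tetrahydrofuran F23 with no arene position left for the competing closure. Bu3SnH with AIBN in toluene at 90 °C removes the bromine and gives 49.

## Further compounds

F1 | step 12 | methyl 3-methoxy-4-(methoxymethoxy)-5-vinylbenzoate | COC(=O)c1cc(OC)c(OCOC)c(C=C)c1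
F2 | step 12 | methyl 3-(2-hydroxyethyl)-5-methoxy-4-(methoxymethoxy)benzoate | COC(=O)c1cc(OC)c(OCOC)c(CCO)c1
F3 | step 12 | [3-methoxy-5-(methoxycarbonyl)-2-(methoxymethoxy)phenyl]acetic acid | COC(=O)c1cc(OC)c(OCOC)c(CC(O)=O)c1
F4 | step 12 | methyl 3-{2-[(R)-4-benzyl-2-oxooxazolidin-3-yl]-2-oxoethyl}-5-methoxy-4-(methoxymethoxy)benzoate | COC(=O)c1cc(OC)c(OCOC)c(CC(=O)N2[C@H](Cc3ccccc3)COC2=O)c1
F5 | step 12 | (R)-4-benzyl-3-{(2R,3R)-3-hydroxy-2-[3-methoxy-5-(methoxycarbonyl)-2-(methoxymethoxy)phenyl]-3-ArE-propanoyl}oxazolidin-2-one | COC(=O)c1cc(OC)c(OCOC)c(c1)[C@@H](C(=O)N1[C@H](Cc2ccccc2)COC1=O)[C@@H](O)c1ccc(O[Si](C(C)C)(C(C)C)C(C)C)c(OC)c1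
F6 | step 12 | methyl 3-[(1R,2S)-1,3-dihydroxy-1-ArE-propan-2-yl]-5-methoxy-4-(methoxymethoxy)benzoate | COC(=O)c1cc(OC)c(OCOC)c(c1)[C@@H](CO)[C@@H](O)c1ccc(O[Si](C(C)C)(C(C)C)C(C)C)c(OC)c1
F7 | step 12 | methyl (2R,3S)-3-(hydroxymethyl)-7-methoxy-2-ArE-2,3-dihydrobenzofuran-5-carboxylate | COC(=O)c1cc(OC)c2c(c1)[C@@H](CO)[C@H](c1ccc(O[Si](C(C)C)(C(C)C)C(C)C)c(OC)c1)O2
F8 | step 18 | Ar(DE)–CHO | O=Cc1cc(OC)c2c(c1)[C@@H](CO[Si](C(C)C)(C(C)C)C(C)C)[C@H](c1ccc(O[Si](C(C)C)(C(C)C)C(C)C)c(OC)c1)O2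
F9 | step 18 | methyl 3-{2-[(S)-4-benzyl-2-oxooxazolidin-3-yl]-2-oxoethyl}-5-methoxy-4-(methoxymethoxy)benzoate | COC(=O)c1cc(OC)c(OCOC)c(CC(=O)N2[C@@H](Cc3ccccc3)COC2=O)c1
F10 | step 18 | (S)-4-benzyl-3-{(2S,3S)-3-hydroxy-2-[3-methoxy-5-(methoxycarbonyl)-2-(methoxymethoxy)phenyl]-3-Ar(DE)-propanoyl}oxazolidin-2-one | COC(=O)c1cc(OC)c(OCOC)c(c1)[C@H](C(=O)N1[C@@H](Cc2ccccc2)COC1=O)[C@H](O)c1cc(OC)c2c(c1)[C@@H](CO[Si](C(C)C)(C(C)C)C(C)C)[C@H](c1ccc(O[Si](C(C)C)(C(C)C)C(C)C)c(OC)c1)O2
F11 | step 18 | methyl 3-[(1S,2R)-1,3-dihydroxy-1-Ar(DE)-propan-2-yl]-5-methoxy-4-(methoxymethoxy)benzoate | COC(=O)c1cc(OC)c(OCOC)c(c1)[C@H](CO)[C@H](O)c1cc(OC)c2c(c1)[C@@H](CO[Si](C(C)C)(C(C)C)C(C)C)[C@H](c1ccc(O[Si](C(C)C)(C(C)C)C(C)C)c(OC)c1)O2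
F12 | step 18 | methyl (2S,3R)-3-(hydroxymethyl)-7-methoxy-2-Ar(DE)-2,3-dihydrobenzofuran-5-carboxylate | COC(=O)c1cc(OC)c2c(c1)[C@H](CO)[C@@H](c1cc(OC)c3c(c1)[C@@H](CO[Si](C(C)C)(C(C)C)C(C)C)[C@H](c1ccc(O[Si](C(C)C)(C(C)C)C(C)C)c(OC)c1)O3)O2
F13 | step 22 | Ar(CDE)–CHO | O=Cc1cc(OC)c2c(c1)[C@H](CO[Si](C(C)C)(C(C)C)C(C)C)[C@@H](c1cc(OC)c3c(c1)[C@@H](CO[Si](C(C)C)(C(C)C)C(C)C)[C@H](c1ccc(O[Si](C(C)C)(C(C)C)C(C)C)c(OC)c1)O3)O2
F14 | step 22 | (S)-4-benzyl-3-{(2S,3S)-3-hydroxy-2-[3-methoxy-5-(methoxycarbonyl)-2-(methoxymethoxy)phenyl]-3-Ar(CDE)-propanoyl}oxazolidin-2-one | COC(=O)c1cc(OC)c(OCOC)c(c1)[C@H](C(=O)N1[C@@H](Cc2ccccc2)COC1=O)[C@H](O)c1cc(OC)c2c(c1)[C@H](CO[Si](C(C)C)(C(C)C)C(C)C)[C@@H](c1cc(OC)c3c(c1)[C@@H](CO[Si](C(C)C)(C(C)C)C(C)C)[C@H](c1ccc(O[Si](C(C)C)(C(C)C)C(C)C)c(OC)c1)O3)O2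
F15 | step 22 | methyl 3-[(1S,2R)-1,3-dihydroxy-1-Ar(CDE)-propan-2-yl]-5-methoxy-4-(methoxymethoxy)benzoate | COC(=O)c1cc(OC)c(OCOC)c(c1)[C@H](CO)[C@H](O)c1cc(OC)c2c(c1)[C@H](CO[Si](C(C)C)(C(C)C)C(C)C)[C@@H](c1cc(OC)c3c(c1)[C@@H](CO[Si](C(C)C)(C(C)C)C(C)C)[C@H](c1ccc(O[Si](C(C)C)(C(C)C)C(C)C)c(OC)c1)O3)O2
F16 | step 22 | methyl (2S,3R)-3-(hydroxymethyl)-7-methoxy-2-Ar(CDE)-2,3-dihydrobenzofuran-5-carboxylate | COC(=O)c1cc(OC)c2c(c1)[C@H](CO)[C@@H](c1cc(OC)c3c(c1)[C@H](CO[Si](C(C)C)(C(C)C)C(C)C)[C@@H](c1cc(OC)c4c(c1)[C@@H](CO[Si](C(C)C)(C(C)C)C(C)C)[C@H](c1ccc(O[Si](C(C)C)(C(C)C)C(C)C)c(OC)c1)O4)O3)O2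
F17 | step 5 | methyl 3-[(dimethylamino)methyl]-4-hydroxy-5-methoxybenzoate | COC(=O)c1cc(OC)c(O)c(CN(C)C)c1
F18 | step 5 | methyl 4-hydroxy-3-methoxy-5-[(p-tolylsulfonyl)methyl]benzoate | COC(=O)c1cc(OC)c(O)c(CS(=O)(=O)c2ccc(C)cc2)c1
F19 | step 5 | methyl 4-hydroxy-3-[2-hydroxy-1-(p-tolylsulfonyl)ethyl]-5-methoxybenzoate (racemic) | COC(=O)c1cc(OC)c(O)c(c1)C(CO)S(=O)(=O)c1ccc(C)cc1
F20 | step 31 | (S)-4-[2-bromo-5-methoxy-4-(triisopropylsilyloxy)benzyl]dihydrofuran-2(3H)-one | O=C1C[C@H](Cc2cc(OC)c(O[Si](C(C)C)(C(C)C)C(C)C)cc2Br)CO1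
F21 | step 31 | (3R,4S)-4-[2-bromo-5-methoxy-4-(triisopropylsilyloxy)benzyl]-3-[hydroxy(Ar(BCDE))methyl]dihydrofuran-2(3H)-one (carbinol epimers) | O=C1OC[C@@H](Cc2cc(OC)c(O[Si](C(C)C)(C(C)C)C(C)C)cc2Br)[C@@H]1C(O)c1cc(OC)c2c(c1)[C@H](CO[Si](C(C)C)(C(C)C)C(C)C)[C@@H](c1cc(OC)c3c(c1)[C@H](CO[Si](C(C)C)(C(C)C)C(C)C)[C@@H](c1cc(OC)c4c(c1)[C@@H](CO[Si](C(C)C)(C(C)C)C(C)C)[C@H](c1ccc(O[Si](C(C)C)(C(C)C)C(C)C)c(OC)c1)O4)O3)O2
F22 | step 31 | (2S,3S)-3-[2-bromo-5-methoxy-4-(triisopropylsilyloxy)benzyl]-2-[hydroxy(Ar(BCDE))methyl]butane-1,4-diol (carbinol epimers) | OC[C@@H](Cc1cc(OC)c(O[Si](C(C)C)(C(C)C)C(C)C)cc1Br)[C@@H](CO)C(O)c1cc(OC)c2c(c1)[C@H](CO[Si](C(C)C)(C(C)C)C(C)C)[C@@H](c1cc(OC)c3c(c1)[C@H](CO[Si](C(C)C)(C(C)C)C(C)C)[C@@H](c1cc(OC)c4c(c1)[C@@H](CO[Si](C(C)C)(C(C)C)C(C)C)[C@H](c1ccc(O[Si](C(C)C)(C(C)C)C(C)C)c(OC)c1)O4)O3)O2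
F23 | step 31 | {(2R,3S,4S)-2-Ar(BCDE)-4-[2-bromo-5-methoxy-4-(triisopropylsilyloxy)benzyl]tetrahydrofuran-3-yl}methanol | COc1cc(C[C@@H]2CO[C@@H](c3cc(OC)c4c(c3)[C@H](CO[Si](C(C)C)(C(C)C)C(C)C)[C@@H](c3cc(OC)c5c(c3)[C@H](CO[Si](C(C)C)(C(C)C)C(C)C)[C@@H](c3cc(OC)c6c(c3)[C@@H](CO[Si](C(C)C)(C(C)C)C(C)C)[C@H](c3ccc(O[Si](C(C)C)(C(C)C)C(C)C)c(OC)c3)O6)O5)O4)[C@@H]2CO)c(Br)cc1O[Si](C(C)C)(C(C)C)C(C)C
A1 | alternative 1 | dimethyl (2S,3S)-2-[3-bromo-5-methoxy-4-(pivaloyloxy)phenyl]-7-methoxy-2,3-dihydrobenzofuran-3,5-dicarboxylate (trans) | COC(=O)c1cc(OC)c2c(c1)[C@H](C(=O)OC)[C@@H](c1cc(OC)c(OC(=O)C(C)(C)C)c(Br)c1)O2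
A2 | alternative 1 | methyl (2S)-2-[3-bromo-5-methoxy-4-(pivaloyloxy)phenyl]-8-methoxy-4-oxochromane-6-carboxylate | COC(=O)c1cc(OC)c2O[C@H](c3cc(OC)c(OC(=O)C(C)(C)C)c(Br)c3)CC(=O)c2c1
A3 | alternative 2 | trans-disubstituted menthyloxy butyrolactone carrying the ring A dithiane and the carbinol from the ring B aldehyde (C7 epimers), TBS ethers | COc5cc(C6(SCCCS6)[C@@H]7[C@@H](O[C@H]8C[C@@H](C)CC[C@@H]8C(C)C)OC(=O)[C@H]7C(O)c1cc(OC)c2c(c1)[C@H](CO[Si](C)(C)C(C)(C)C)[C@@H](c1cc(OC)c3c(c1)[C@H](CO[Si](C)(C)C(C)(C)C)[C@@H](c1cc(OC)c4c(c1)[C@@H](CO[Si](C)(C)C(C)(C)C)[C@H](c1ccc(O[Si](C)(C)C(C)(C)C)c(OC)c1)O4)O3)O2)ccc5O[Si](C)(C)C(C)(C)C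
A4 | alternative 2 | 2-[4-(tert-butyldimethylsilyloxy)-3-methoxyphenyl]-1,3-dithiane | COc1cc(C2SCCCS2)ccc1O[Si](C)(C)C(C)(C)C
A5 | alternative 2 | (5S)-5-[(1S,2R,5S)-menthyloxy]furan-2(5H)-one | O=C1C=C[C@@H](O[C@H]2C[C@@H](C)CC[C@@H]2C(C)C)O1
A6 | alternative 2 | ring B aldehyde carrying units 1 to 3 as tert-butyldimethylsilyl ethers | O=Cc1cc(OC)c2c(c1)[C@H](CO[Si](C)(C)C(C)(C)C)[C@@H](c1cc(OC)c3c(c1)[C@H](CO[Si](C)(C)C(C)(C)C)[C@@H](c1cc(OC)c4c(c1)[C@@H](CO[Si](C)(C)C(C)(C)C)[C@H](c1ccc(O[Si](C)(C)C(C)(C)C)c(OC)c1)O4)O3)O2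
A7 | alternative 3 | trans,trans bis(dihydrobenzofuran) triester with unit 3 attached | COC(=O)c1cc(OC)c2c(c1)[C@H](C(=O)OC)[C@@H](c1cc(OC)c3c(c1)[C@H](C(=O)OC)[C@@H](c1cc(OC)c4c(c1)[C@@H](CO[Si](C)(C)C(C)(C)C)[C@H](c1ccc(O[Si](C)(C)C(C)(C)C)c(OC)c1)O4)O3)O2
A8 | alternative 3 | bis(aryl diazoacetate) with ring B–O–CH2–ring C and ring C–O–CH2–ring D ether links and unit 3 attached | COC(=O)c1cc(OC)c(OCc2cc(OC)c(OCc3cc(OC)c4c(c3)[C@@H](CO[Si](C)(C)C(C)(C)C)[C@H](c3ccc(O[Si](C)(C)C(C)(C)C)c(OC)c3)O4)c(c2)C(=[N+]=[N-])C(=O)OC)c(c1)C(=[N+]=[N-])C(=O)OC
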